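## Analysis of the target

The target 18, [(3R,4S,5R,6S)-5-(benzoyloxy)-3,4,6-trihydroxycyclohex-1-en-1-yl]methyl benzoate, is a single carbocycle. Its C1=C2 double bond carries the exocyclic carbon C7 (as CH2OBz) on C1, and C3, C4, C5 and C6 are four contiguous oxygen-bearing stereocentres; this ring numbering is used for every intermediate below. O4 and O5 are cis to each other, whereas O3 and O6, cis to each other in a 1,4-relationship across the alkene, both lie on the opposite face, so each end of the cis pair is trans to its outer neighbour. The sensitive points are the two benzoates, which can migrate to neighbouring free hydroxyls under base, the two allylic carbinols C3 and C6, and the ease with which ketone-level intermediates of this oxygenation pattern dehydrate to phenols. The skeleton is simple (only C7 lies outside the ring); the difficulty is to set four stereocentres on a ring with no carbon stereocentre to lean on, and then to tell four secondary oxygens apart so that only O5 is acylated. The plan rests on the unit O3–C3–C2=C1–C6–O6 with both oxygens on one face: a 1,4-dioxygenated 2-ene is what a [4+2] addition of O2 to a 1,3-diene leaves, and with the cis-diol C4/C5 on the other face it is the anti adduct of singlet oxygen with an arene cis-dihydrodiol. A halogen on C6 of that diene breaks the symmetry of the two termini: after O–O reduction C6 falls to a ketone and C3 stays a carbinol, so C1 becomes an enone α-carbon that can take up C7, and C6 is left to be set by a directed reduction.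

## Retrosynthetic reasoning

**18 ⇒ 17 (O3–Si).** The silyl ether on O3 is removed last, under acidic fluoride, because after that point no base should touch a molecule with two benzoates beside three free hydroxyls. O3 is the first hydroxyl to appear in the route, and capping it at once reduces the later problem of four secondary oxygens to one of three.

**17 ⇒ 14 + 15 (O5–acyl bond).** The O5 benzoate is cut back to triol 14 and trimethyl orthobenzoate 15. In 14 only O4 and O5 are cis, so only they can be bridged as the cyclic orthoester 16, and mild aqueous acid should open 16 to the ester on the axial oxygen. The choice among three hydroxyls thus becomes a choice between two that is governed by ring conformation and not by small rate differences.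

**14 ⇒ 13 ⇒ 12 (C6–H, then the isopropylidene group).** The C6 carbinol is traced to the ketone 13. A hydride source that is activated only by a neighbouring hydroxyl will be carried by O4 and O5 on the lower face and must leave O6 on the upper face, trans to O5. This is why the acetonide of 12 is removed before the reduction and not after it: on 12 an external hydride would approach anti to the dioxolane and give the C6 epimer.

**12 ⇒ 10 + 11 and 10 ⇒ 8 + 9 (O7–acyl, then C1–C7).** C7–OH is the only free hydroxyl in 10, so its benzoylation with benzoyl chloride 11 needs no selectivity. The C1–C7 bond is the only C–C bond outside the ring and creates no stereocentre. C1 is the α-carbon of the C6 enone in 8, so the bond is made by an amine-catalysed aldol-type addition to formaldehyde 9.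

**8 ⇒ 6 + 7 (O3–Si).** The lone hydroxyl of 6 is silylated with tert-butyl(chloro)diphenylsilane 7. This silyl group is chosen because it has to survive two later aqueous-acid steps.

**6 ⇒ 5 (O–O, and the C6 carbonyl).** The C6 carbonyl and the C3 hydroxyl of 6 are the two halves of a peroxide. In 5 the bromine on the C6 bridgehead ensures that two-electron reduction of the O–O bond ends in a ketone at C6 only, with C3 keeping its configuration because no C–O bond is broken.

**5 ⇒ 3 + 4 (C3–O and C6–O).** Both C–O bonds are cut together. The forward reaction is the [4+2] addition of singlet dioxygen 4 to the diene C6=C1–C2=C3 of 3. It has to deliver both oxygens to the face opposite the dioxolane, which fixes C3 and C6 relative to C4 and C5 in one step.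

**3 ⇒ 1 + 2.** The acetonide 3 is one step from the commercial diol 1, a fermentation product made by enzymatic arene cis-dihydroxylation, and 2,2-dimethoxypropane 2. The absolute configuration of C4 and C5, and from it that of the whole target, is bought with 1.

## Alternatives that were turned down

**Alternative 1: Ferrier carbocyclization.**
- Disconnection: the ring bond C2–C3 is cut as an aldol bond, unfolding the carbocycle into a pyranoside with an exocyclic enol ether, derived from a galacto-configured hexose.
- Forward key step: mercury bis(trifluoroacetate) A2, a divalent mercury salt used in catalytic amount in aqueous organic solvent, hydrates the exocyclic enol ether. The hemiacetal opens to the aldehyde, and the mercury enolate closes the six-membered ring on it. The product is the β-hydroxy cyclohexanone A1, with the ketone at C1, a methylene at C2, the benzoate already on O5 and silyl ethers on O4 and O6.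
- For it: on one point it is stronger than the chosen plan. The ring oxygens arrive already differentiated, so nothing like step 9 is needed. It also needs neither light nor a fermentation product.
- Against it: A1 has neither C7 nor the C1=C2 double bond. The ketone would have to be turned regioselectively into a C1=C2 enol derivative and homologated, while the β-hydroxyl on C3 is placed for E1cB loss toward a C2=C3 enone, which would erase C3 and misplace the alkene. The C3 configuration is decided in the aldol event and not by a rigid element. The sugar precursor needs an inversion and several selective protections, and the mercury salt A2 is an unwelcome reagent even in catalytic amount.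
- Comparison: the route would be roughly twice as long, and its weak point lies after the key step. The chosen plan gives up pre-differentiated oxygens but obtains O3, O6 and the alkene position in one pericyclic step two steps from commercial material, and attaches C7 to the only enone α-carbon available.

**Alternative 2: intramolecular Morita–Baylis–Hillman closure.**
- Disconnection: C1–C6, opening the ring to an acyclic enoate aldehyde (ester carbon C7 on C1, C1=C2, silyloxy on C3, acetonide on C4/C5, aldehyde at C6) built from an arabino-configured pentose.
- Forward key step: a nucleophilic trialkylphosphine adds to C2, the enolate carbon C1 attacks the C6 aldehyde, and loss of the phosphine restores C1=C2, giving the hydroxy ester A3.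
- For it: on skeletal economy this step is stronger than anything in the chosen route. One operation makes the ring, places C7 on C1 one reduction away from the target, fixes the alkene and delivers the C6 hydroxyl; the chosen route needs steps 5 and 8 for the same result.
- Against it: C6 is created by addition to an α-alkoxy aldehyde under reversible conditions, so its configuration (trans to O5) rests on modest 1,2-induction. The phosphonium enolate can expel the silyloxy group on C3, and the aldehyde can epimerise at C5. The acyclic precursor costs many steps (chain extension, selective protection, terminal oxidation), and ester reduction plus O6/O7 differentiation follow the key step. The endgame (acetonide removal, O5 acylation, desilylation) is the same as here.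
- Comparison: the length is similar or greater, with the stereochemical risk inside the key step. The chosen cycloaddition cannot give a C3 or C6 epimer as long as the facial bias holds, and C6 is set later by an internally delivered hydride.

**Alternative 3: sulfur-ylide homologation of a chiral-pool enone.**
- Disconnection: C1–C7 and C7–O, leading to a C1 ketone conjugated to a C2=C3 alkene, with the C4/C5 acetonide and a C6 silyl ether, taken from a shikimate-pathway chiral-pool cyclohexane.
- Forward key step: a sulfonium methylide adds 1,2 to the C1 carbonyl anti to the C6 silyloxy group, and the alkoxide displaces the sulfide to close the spiro-oxirane A4. The former carbonyl oxygen becomes O7 and sits cis to O6.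
- For it: the chiral pool is cheap. On the C7 problem it is at least as good as the chosen route, because C1–C7 and C7–O form together and no ketone remains to be reduced. A later SN2′ opening of the vinyl oxirane at C3 would transpose the alkene to C1=C2 and bring in O3 in one step.
- Against it: that SN2′ step carries the C3 stereocentre. The oxygen must enter trans to O4, on the face of the departing oxirane oxygen. This calls for a double-inversion metal π-allyl pathway with the metal on the acetonide-shielded face, or else an acid-mediated opening without facial control. The precursor enone needs an oxygen at C6 that the pool material, with only three contiguous carbinols, does not supply. Vinyl oxiranes of this kind ionise easily.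
- Comparison: C3 is the weak point, whereas the chosen route fixes C3 and C6 together in the cycloaddition. The step count to A4 alone exceeds that to 6.

Key step: step 2

Remarks on the chemistry:
- The silyl group on O3 is tert-butyldiphenylsilyl, so that it outlasts the aqueous acid of steps 7 and 9.
- The spent thiourea of step 3 is booked as urea and elemental sulfur, taken as the fate of its S-oxide in moist methanol.

## Route

**Step 1**
Reactants: 1 (1S,2S)-3-bromocyclohexa-3,5-diene-1,2-diol; 2 2,2-dimethoxypropane
Product: 3 (3aS,7aS)-4-bromo-2,2-dimethyl-3a,7a-dihydro-1,3-benzodioxole (acetonide of 1)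
Conditions: Me2C(OMe)2, p-TsOH·H2O (cat.), CH2Cl2, 0 °C to rt; Et3N
Reagents that add atoms: 2,2-dimethoxypropane (2), COC(C)(C)OC
Why: Acid-catalysed transketalisation of a cis-1,2-diol; no stereocentre is touched. A short reaction time and a basic quench should prevent acid-promoted aromatisation, and 3 is used at once because dienes of this type dimerise by Diels–Alder reaction on standing.

**Step 2**
Reactants: 3 bromodiene acetonide; 4 dioxygen
Product: 5 bromo endoperoxide acetonide (1-bromo-7,8-isopropylidenedioxy-2,3-dioxabicyclo[2.2.2]oct-5-ene; peroxide bridge from C3 to C6 on the face opposite to the dioxolane, bromine on the C6 bridgehead)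
Conditions: O2, tetraphenylporphyrin (cat.), hν (visible), CH2Cl2, −30 °C
Reagents that add atoms: dioxygen (4), O=O
Why: Energy transfer from the excited porphyrin gives singlet dioxygen, which adds as the 2π partner to the s-cis diene C6=C1–C2=C3, held planar by the ring, in a concerted suprafacial [4+2] cycloaddition; the closest known reaction type is the singlet-oxygen Diels–Alder addition to cyclohexa-1,3-dienes, including halogenated arene cis-dihydrodiol acetonides. The one ring that forms, the 3,6-dihydro-1,2-dioxine C3–O–O–C6–C1=C2, is closed by this pericyclic cycloaddition with both C–O bonds made in the same step, which turns the carbocycle into a 2,3-dioxabicyclo[2.2.2]oct-5-ene. The new stereocentres C3 and C6 are tied to each other by the suprafacial mode (both oxygens on one face) and to C4/C5 by the cis-fused dioxolane, whose inward methyl group covers the syn face, so both oxygens should arrive anti. Facial selectivity is the only selectivity the step needs: dioxygen is symmetric, so there is no regiochemical question, and the locked cisoid geometry should favour the [4+2] mode over an ene reaction at C4–H. Bromine on C6 lowers the diene HOMO only slightly and ends on the bridgehead, where step 3 needs it. Low temperature and dilution should hold back Diels–Alder dimerisation of 3 and thermal rearrangement of the peroxide, which is carried on without storage.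

**Step 3**
Reactants: 5 bromo endoperoxide acetonide
Product: 6 (4R,5S,6S)-4-hydroxy-5,6-(isopropylidenedioxy)cyclohex-2-en-1-one (target numbering: C6 ketone, C1=C2, C3–OH trans to the C4/C5 dioxolane)
Conditions: thiourea, NaHCO3, MeOH/H2O (20:1), 0 °C to rt
Reagents that add atoms: none
Why: Thiourea reduction of an endoperoxide: sulfur attacks the O–O bond, and the C6 alkoxide, which also carries bromine, expels bromide to give the ketone while C3 stays a carbinol with unchanged configuration because no C–O bond breaks. Solid NaHCO3 takes up the HBr so that the acetonide is not exposed to acid.

**Step 4**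
Reactants: 6 hydroxy enone; 7 tert-butyl(chloro)diphenylsilane
Product: 8 O3-tert-butyldiphenylsilyl ether of 6 (4-(tert-butyldiphenylsilyloxy)-5,6-(isopropylidenedioxy)cyclohex-2-en-1-one; silyloxy group trans to the dioxolane, configuration as in 6)
Conditions: TBDPSCl, imidazole, DMF, 0 °C to rt
Reagents that add atoms: tert-butyl(chloro)diphenylsilane (7), CC(C)(C)[Si](Cl)(c1ccccc1)c1ccccc1
Why: Imidazole-promoted silylation of the only hydroxyl; the conditions are too mild to enolise the ketone toward C5. This silyl ether is far more stable to acid than a tert-butyldimethylsilyl ether and should survive steps 7 and 9.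

**Step 5**
Reactants: 8 silyl enone; 9 formaldehyde
Product: 10 C1-hydroxymethyl enone (4-(tert-butyldiphenylsilyloxy)-2-(hydroxymethyl)-5,6-(isopropylidenedioxy)cyclohex-2-en-1-one; ring configuration as in 8)
Conditions: aq. CH2O (37%), DMAP (0.3 equiv), THF/H2O, rt
Reagents that add atoms: formaldehyde (9), C=O
Why: Morita–Baylis–Hillman reaction: DMAP adds to C2 anti to the silyloxy group, the resulting C1 enolate adds to formaldehyde, and loss of DMAP restores C1=C2. No stereocentre is formed, and C1 is the only enone α-carbon, so the position of C7 is unambiguous.

**Step 6**
Reactants: 10 C1-hydroxymethyl enone; 11 benzoyl chloride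
Product: 12 C7 benzoate of 10 ([3-(tert-butyldiphenylsilyloxy)-4,5-(isopropylidenedioxy)-6-oxocyclohex-1-en-1-yl]methyl benzoate in target numbering; ring configuration as in 8)
Conditions: BzCl, pyridine, CH2Cl2, 0 °C
Reagents that add atoms: benzoyl chloride (11), O=C(Cl)c1ccccc1
Why: Acylation of the only free, primary hydroxyl. No stronger nucleophilic amine is added, because allylic esters of this Baylis–Hillman type can undergo SN2′ displacement by such catalysts.

**Step 7**
Reactants: 12 C7 benzoate acetonide
Product: 13 diol enone ([3-(tert-butyldiphenylsilyloxy)-4,5-dihydroxy-6-oxocyclohex-1-en-1-yl]methyl benzoate; cis-diol at C4/C5, O3 on the opposite face)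
Conditions: TFA/H2O (4:1), CH2Cl2, 0 °C to rt
Reagents that add atoms: none
Why: Acid hydrolysis of the isopropylidene acetal; the benzoate, the enone and the acid-stable silyl ether should survive. Hydroxy enones of this oxygenation pattern are known to tolerate such conditions when kept cold and worked up promptly.

**Step 8**
Reactants: 13 diol enone
Product: 14 triol ([3-(tert-butyldiphenylsilyloxy)-4,5,6-trihydroxycyclohex-1-en-1-yl]methyl benzoate; O4 and O5 cis, O3 and O6 on the opposite face, ring configuration as in 18)
Conditions: Me4NBH(OAc)3, MeCN/AcOH (1:1), −20 °C
Reagents that add atoms: none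
Why: Evans–Saksena hydroxyl-directed reduction: acetate on boron exchanges for the C4 hydroxyl (β to the ketone) or the C5 hydroxyl (α to the ketone), and hydride is delivered intramolecularly to the carbonyl face on which these oxygens lie, so O6 should emerge on the opposite face, anti to O4 and trans to O5. The reagent leaves esters and the C=C bond alone and reduces ketones only slowly without such activation.

**Step 9**
Reactants: 14 triol; 15 trimethyl orthobenzoate
Product: 17 O5 benzoate [5-(benzoyloxy)-3-(tert-butyldiphenylsilyloxy)-4,6-dihydroxycyclohex-1-en-1-yl]methyl benzoate, via C4/C5 cyclic methyl orthobenzoate 16 (not isolated)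
Conditions: PhC(OMe)3, CSA (cat.), MeCN, rt; then AcOH/H2O (4:1), rt
Reagents that add atoms: trimethyl orthobenzoate (15), COC(OC)(OC)c1ccccc1; water, O
Why: Acid-catalysed orthoester exchange should select the only cis-diol (O4/O5); O6 is trans to O5 and on the far face. Aqueous acid then converts 16 through the dioxolanylium ion and its hemiorthoester to a hydroxy ester, and such collapses favour the axial ester. The half-chair with the C6 hydroxyl pseudoaxial (less A(1,2) strain against the C1 substituent) and the C3 silyloxy group pseudoequatorial makes O5 axial, so the benzoate should end on O5.

**Step 10**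
Reactants: 17 O5 benzoate silyl ether
Product: 18 [(3R,4S,5R,6S)-5-(benzoyloxy)-3,4,6-trihydroxycyclohex-1-en-1-yl]methyl benzoate
Conditions: HF·pyridine (excess), THF, 0 °C to rt
Reagents that add atoms: none
Why: Fluoride-driven cleavage of the Si–O bond in a non-basic medium, which should leave both benzoates where they are and not ionise the allylic carbinols.

## Compound list

1 | (1S,2S)-3-bromocyclohexa-3,5-diene-1,2-diol | BrC1=CC=C[C@H](O)[C@@H]1O | starting material
2 | 2,2-dimethoxypropane | COC(C)(C)OC | starting material
3 | (3aS,7aS)-4-bromo-2,2-dimethyl-3a,7a-dihydro-1,3-benzodioxole (acetonide of 1) | BrC1=CC=C[C@@H]2OC(C)(C)O[C@H]12 | intermediate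
4 | dioxygen | O=O | starting material
5 | bromo endoperoxide acetonide (peroxide bridge C3 to C6 anti to the dioxolane, Br on C6) | C1=C[C@@H](OO2)[C@@H]3OC(C)(C)O[C@@H]3[C@]12Br | intermediate
6 | (4R,5S,6S)-4-hydroxy-5,6-(isopropylidenedioxy)cyclohex-2-en-1-one | O=C1C=C[C@@H](O)[C@@H]2OC(C)(C)O[C@H]12 | intermediate
7 | tert-butyl(chloro)diphenylsilane | CC(C)(C)[Si](Cl)(c1ccccc1)c1ccccc1 | starting material
8 | O3-tert-butyldiphenylsilyl ether of 6 | O=C1C=C[C@@H](O[Si](c2ccccc2)(c2ccccc2)C(C)(C)C)[C@@H]2OC(C)(C)O[C@H]12 | intermediate
9 | formaldehyde | C=O | starting material
10 | C1-hydroxymethyl enone (2-(hydroxymethyl) derivative of 8) | O=C1C(CO)=C[C@@H](O[Si](c2ccccc2)(c2ccccc2)C(C)(C)C)[C@@H]2OC(C)(C)O[C@H]12 | intermediate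
11 | benzoyl chloride | O=C(Cl)c1ccccc1 | starting material
12 | C7 benzoate of 10 | O=C1C(COC(=O)c2ccccc2)=C[C@@H](O[Si](c2ccccc2)(c2ccccc2)C(C)(C)C)[C@@H]2OC(C)(C)O[C@H]12 | intermediate
13 | diol enone: [3-(tert-butyldiphenylsilyloxy)-4,5-dihydroxy-6-oxocyclohex-1-en-1-yl]methyl benzoate (O4/O5 cis, O3 trans to them) | O=C1C(COC(=O)c2ccccc2)=C[C@@H](O[Si](c2ccccc2)(c2ccccc2)C(C)(C)C)[C@H](O)[C@@H]1O | intermediate
14 | triol: [3-(tert-butyldiphenylsilyloxy)-4,5,6-trihydroxycyclohex-1-en-1-yl]methyl benzoate (ring configuration as in 18) | O=C(OCC1=C[C@@H](O[Si](c2ccccc2)(c2ccccc2)C(C)(C)C)[C@H](O)[C@H](O)[C@H]1O)c1ccccc1 | intermediate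
15 | trimethyl orthobenzoate | COC(OC)(OC)c1ccccc1 | starting material
16 | C4/C5 cyclic methyl orthobenzoate of 14 (2-methoxy-2-phenyl-1,3-dioxolane cis-fused at C4/C5; either configuration at the orthoester carbon) | O=C(OCC1=C[C@@H](O[Si](c2ccccc2)(c2ccccc2)C(C)(C)C)[C@@H]2OC(OC)(c3ccccc3)O[C@@H]2[C@H]1O)c1ccccc1 | intermediate
17 | [5-(benzoyloxy)-3-(tert-butyldiphenylsilyloxy)-4,6-dihydroxycyclohex-1-en-1-yl]methyl benzoate (ring configuration as in 18) | O=C(OCC1=C[C@@H](O[Si](c2ccccc2)(c2ccccc2)C(C)(C)C)[C@H](O)[C@H](OC(=O)c2ccccc2)[C@H]1O)c1ccccc1 | intermediate
18 | [(3R,4S,5R,6S)-5-(benzoyloxy)-3,4,6-trihydroxycyclohex-1-en-1-yl]methyl benzoate | O=C(OCC1=C[C@@H](O)[C@H](O)[C@H](OC(=O)c2ccccc2)[C@H]1O)c1ccccc1 | target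

## Step count and least certain steps

Total step count: 10. Longest linear sequence: 10 steps (1 to 18); the route is fully linear.

**Step 2 (key step).** The most likely failures are Diels–Alder dimerisation of the diene before it meets singlet oxygen, slow cycloaddition of the slightly electron-poor bromodiene with bleaching of the sensitiser, and thermal rearrangement of the strained bromo peroxide during handling. The fallback installs the two oxygens one after the other without a peroxide. It sets out from 3. Epoxidation with mCPBA (CH2Cl2, 0 °C) at the more electron-rich C2=C3 alkene, anti to the dioxolane, should give the bromo vinyl epoxide F1. PhSeSePh/NaBH4 in EtOH should open it at the allylic carbon C2 with inversion to the trans hydroxy selenide F2, leaving O3 on the correct face. Oxidation with H2O2 (pyridine, CH2Cl2, 0 °C) should give the allylic selenoxide F3. Its [2,3]-sigmatropic shift puts oxygen on C6 and moves the alkene to C1=C2, giving the C6 bromo selenenate F4, which collapses to the ketone with loss of selenium and bromine from C6. The sequence comes back to the route at 6.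

**Step 9.** The collapse of the hemiorthoester may show poor regioselectivity if neither half-chair dominates, so that part of the benzoate ends on O4. Further risks are exchange of the orthoester onto the free C6 hydroxyl and acid-promoted benzoyl migration. The fallback places the benzoate before the ketone is reduced, where the two hydroxyls differ intrinsically. It sets out from 13. O5 is the α-ketol hydroxyl, the more acidic one, flanked by the flat carbonyl, whereas O4 is buried beside the silyl ether. Benzoyl chloride 11 (1 equiv, pyridine, CH2Cl2, −40 °C) should therefore give the O5 benzoate of the diol enone F5. Reduction with Me4NBH(OAc)3 (MeCN/AcOH, −20 °C), now directed by the C4 hydroxyl alone, should give the 1,3-anti alcohol. This is 17, where the fallback rejoins the route, bypassing 14 and 16.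

**Step 8.** Hydride transfer to a hindered, cross-conjugated ketone may be sluggish, which would let undirected reduction erode the facial selectivity, and the α-ketol may isomerise in acetic acid. The fallback replaces internal delivery by external attack followed by inversion. It sets out from 12. Luche reduction (NaBH4, CeCl3·7H2O, MeOH, −78 °C) should attack anti to the dioxolane and give the C6-epimeric allylic alcohol acetonide F6 (O6 cis to O5). Mitsunobu reaction with chloroacetic acid (PPh3, DIAD, THF, 0 °C) should invert C6 to the chloroacetate F7. Selective methanolysis (Et3N, MeOH, 0 °C), which benzoates should survive, gives the C6 alcohol acetonide F8 with the target configuration, and TFA/H2O removes the acetonide. The fallback comes back at 14 and also avoids the free hydroxy ketone 13.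

**Step 5.** Conjugate addition of the amine at C2 may be slow beside the bulky silyl ether on C3. Prolonged exposure to base and formaldehyde may then cause enolisation toward C5, followed by β-elimination and aromatisation. The fallback makes the C1–C7 bond by cross-coupling. It sets out from 8. α-Iodination (I2, pyridine, CH2Cl2, rt) should give the C1 iodo enone F9. Stille coupling with Bu3SnCH2OH (Pd(PPh3)4, dioxane, 80 °C) should install the hydroxymethyl group. The fallback comes back at 10.

## Further compounds

F1 | step 2 | bromo vinyl epoxide (C2/C3 epoxide of 3, anti to the dioxolane) | BrC1=C[C@H]2O[C@H]2[C@@H]3OC(C)(C)O[C@H]13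
F2 | step 2 | trans hydroxy selenide (C2–SePh syn to the dioxolane, C3–OH anti) | BrC1=C[C@H]([Se]c2ccccc2)[C@@H](O)[C@@H]3OC(C)(C)O[C@H]13
F3 | step 2 | allylic selenoxide (Se-oxide of F2, either configuration at selenium) | BrC1=C[C@H]([Se](=O)c2ccccc2)[C@@H](O)[C@@H]3OC(C)(C)O[C@H]13
F4 | step 2 | C6 bromo selenenate (O–SePh on C6 syn to the dioxolane, alkene at C1=C2, C3–OH anti) | Br[C@@]1(O[Se]c2ccccc2)C=C[C@@H](O)[C@@H]3OC(C)(C)O[C@H]13
F5 | step 9 | O5 benzoate of diol enone 13 | O=C1C(COC(=O)c2ccccc2)=C[C@@H](O[Si](c2ccccc2)(c2ccccc2)C(C)(C)C)[C@H](O)[C@@H]1OC(=O)c1ccccc1
F6 | step 8 | C6-epimeric allylic alcohol acetonide (O6 cis to the dioxolane) | O=C(OCC1=C[C@@H](O[Si](c2ccccc2)(c2ccccc2)C(C)(C)C)[C@@H]2OC(C)(C)O[C@@H]2[C@@H]1O)c1ccccc1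
F7 | step 8 | C6 chloroacetate acetonide with inverted C6 (O6 trans to the dioxolane) | O=C(OCC1=C[C@@H](O[Si](c2ccccc2)(c2ccccc2)C(C)(C)C)[C@@H]2OC(C)(C)O[C@@H]2[C@H]1OC(=O)CCl)c1ccccc1
F8 | step 8 | C6 alcohol acetonide with target configuration at C6 | O=C(OCC1=C[C@@H](O[Si](c2ccccc2)(c2ccccc2)C(C)(C)C)[C@@H]2OC(C)(C)O[C@@H]2[C@H]1O)c1ccccc1
F9 | step 5 | C1 iodo enone (2-iodo derivative of 8) | O=C1C(I)=C[C@@H](O[Si](c2ccccc2)(c2ccccc2)C(C)(C)C)[C@@H]2OC(C)(C)O[C@H]12
A1 | alternative 1 | 5-benzoyloxy-3-hydroxy-4,6-bis(tert-butyldimethylsilyloxy)cyclohexanone (target numbering, ketone at C1) | O=C1C[C@@H](O)[C@H](O[Si](C)(C)C(C)(C)C)[C@H](OC(=O)c2ccccc2)[C@H]1O[Si](C)(C)C(C)(C)C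
A2 | alternative 1 | mercury bis(trifluoroacetate) | [Hg+2].[O-]C(=O)C(F)(F)F.[O-]C(=O)C(F)(F)F
A3 | alternative 2 | ethyl 6-hydroxy-3-(tert-butyldimethylsilyloxy)-4,5-isopropylidenedioxycyclohex-1-ene-1-carboxylate (target numbering) | CCOC(=O)C1=C[C@@H](O[Si](C)(C)C(C)(C)C)[C@@H]2OC(C)(C)O[C@@H]2[C@H]1O
A4 | alternative 3 | vinyl spiro-epoxide (oxirane on C1, oxirane oxygen cis to the C6 silyloxy group) | C1O[C@]12C=C[C@@H]3OC(C)(C)O[C@@H]3[C@H]2O[Si](C)(C)C(C)(C)C
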